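**Strategy.** Iridal is cut in its side chain at the bond between the homogeranyl CH2 and the methyl-bearing sp2 carbon of the alkene C(CH3)=CH–CH2–CH2–C1, where C1 is the quaternary carbon of the cyclohexane. A Zweifel olefination joins homogeranyl pinacolboronate to the alkenyllithium from a (Z)-2-iodoalkene that carries the complete silyl-protected ring. Boron-to-carbon 1,2-migration forms the C–C bond and anti-elimination inverts the olefin, so the required E trisubstituted alkene arises from the easily made Z iodide. The feature exploited is this acyclic trisubstituted alkene. The ring stereocentres C1, C2, C6 and the exocyclic Z alkene at C3 are set beforehand.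

Key step: step 15

Remark on numbering: ring atoms are numbered as in the strategy (not IUPAC). C1 = quaternary carbon (CH3, side chain), C2 = CH carrying the 3-oxypropyl group, C3 = alkylidene carbon, C4 and C5 = CH2, C6 = carbinol carbon. The β face is the face of the C1 methyl.

Remark on step 1: the antipode of the phosphoramidite ligand is assumed to be the one that delivers the alkyl group to the enantiotopic face giving (S)-4; both antipodes are available.

Step 1
Reactants: 1 4,4-dimethoxycyclohexa-2,5-dien-1-one; 2 tert-butyl(3-iodopropoxy)dimethylsilane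
Product: 4 (S)-5-[3-(tert-butyldimethylsilyloxy)propyl]-4,4-dimethoxycyclohex-2-en-1-one, via diorganozinc 3 (not isolated)
Conditions: 2, Et2Zn (neat), CuI (cat.), 50 °C, volatiles removed in vacuo; then Cu(OTf)2 (2 mol%), Feringa binaphthyl bis(1-phenylethyl)phosphoramidite (4 mol%), 1, toluene, −30 °C; aq. NH4Cl
Reagents that add atoms: none
Why: Copper/phosphoramidite-catalysed asymmetric conjugate addition (Feringa) of a functionalised dialkylzinc made by iodine–zinc exchange (Knochel) should desymmetrise the prochiral quinone monoketal, the ligand choosing one enantiotopic face and so setting C2, while the zinc dienolate formed is inert to a second addition.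

Step 2
Reactants: 4 (S)-5-[3-(tert-butyldimethylsilyloxy)propyl]-4,4-dimethoxycyclohex-2-en-1-one
Product: 5 (5S,6S)-5-[3-(tert-butyldimethylsilyloxy)propyl]-4,4-dimethoxy-6-methylcyclohex-2-en-1-one
Conditions: LDA, THF, −78 °C; MeI, DMPU, −78 → −30 °C
Reagents that add atoms: iodomethane, CI
Why: Kinetic enolate alkylation in which the residual enone leaves C1 as the only enolisable position, methyl iodide entering trans to the C2 chain (this centre is re-enolised in step 3).

Step 3
Reactants: 5 (5S,6S)-5-[3-(tert-butyldimethylsilyloxy)propyl]-4,4-dimethoxy-6-methylcyclohex-2-en-1-one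
Product: 6 (5S,6S)-6-allyl-5-[3-(tert-butyldimethylsilyloxy)propyl]-4,4-dimethoxy-6-methylcyclohex-2-en-1-one
Conditions: LDA, THF, −78 → 0 °C; allyl bromide, DMPU, −78 °C → rt
Reagents that add atoms: allyl bromide, C=CCBr
Why: Enolate allylation that builds the quaternary C1, the tetrasubstituted enolate being attacked anti to the pseudoaxial C2 chain, so that allyl ends trans and methyl cis to that chain (the methyl-then-allyl order fixes this sense).

Step 4
Reactants: 6 (5S,6S)-6-allyl-5-[3-(tert-butyldimethylsilyloxy)propyl]-4,4-dimethoxy-6-methylcyclohex-2-en-1-one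
Product: 7 (1S,5S,6S)-6-allyl-5-[3-(tert-butyldimethylsilyloxy)propyl]-4,4-dimethoxy-1,6-dimethylcyclohex-2-en-1-ol
Conditions: MeLi, Et2O/THF, −78 °C; H2O
Reagents that add atoms: methyllithium, [Li]C
Why: 1,2-Addition of methyllithium to a non-enolisable enone, attack coming from the α face anti to the pseudoaxial C1 methyl (the C2 chain also shields the β face), which should place the new C6 methyl α and the hydroxyl β.

Step 5
Reactants: 7 (1S,5S,6S)-6-allyl-5-[3-(tert-butyldimethylsilyloxy)propyl]-4,4-dimethoxy-1,6-dimethylcyclohex-2-en-1-ol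
Product: 8 (4S,5S,6S)-5-allyl-6-[3-(tert-butyldimethylsilyloxy)propyl]-4-hydroxy-4,5-dimethylcyclohex-2-en-1-one
Conditions: PPTS (cat.), acetone/H2O, rt
Reagents that add atoms: water, O
Why: Acid-catalysed hydrolysis of the allylic dimethyl ketal through a conjugated oxocarbenium ion is fast enough under buffered acid to spare the TBS ether and the tertiary alcohol, and it touches no stereocentre.

Step 6
Reactants: 8 (4S,5S,6S)-5-allyl-6-[3-(tert-butyldimethylsilyloxy)propyl]-4-hydroxy-4,5-dimethylcyclohex-2-en-1-one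
Product: 9 (4S,5S,6S)-5-allyl-6-[3-(tert-butyldimethylsilyloxy)propyl]-4,5-dimethyl-4-(triethylsilyloxy)cyclohex-2-en-1-one
Conditions: TESOTf, 2,6-lutidine, CH2Cl2, −78 → 0 °C
Reagents that add atoms: triethylsilyl trifluoromethanesulfonate, CC[Si](CC)(CC)OS(=O)(=O)C(F)(F)F
Why: Silyl triflate silylation of the hindered tertiary alcohol, under which the enone (enolisable only at the hindered C2–H) is not converted to a silyl dienol ether at low temperature with lutidine.

Step 7
Reactants: 9 (4S,5S,6S)-5-allyl-6-[3-(tert-butyldimethylsilyloxy)propyl]-4,5-dimethyl-4-(triethylsilyloxy)cyclohex-2-en-1-one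
Product: 11 (4S,5S,6S)-5-allyl-6-[3-(tert-butyldimethylsilyloxy)propyl]-4,5-dimethyl-4-(triethylsilyloxy)cyclohex-1-en-1-yl trifluoromethanesulfonate, via lithium enolate 10 (not isolated)
Conditions: L-Selectride, THF, −78 °C; then PhNTf2, −78 → 0 °C
Reagents that add atoms: N-phenylbis(trifluoromethanesulfonimide), O=S(=O)(N(c1ccccc1)S(=O)(=O)C(F)(F)F)C(F)(F)F
Why: Reductive triflation, in which conjugate hydride addition to the β-unsubstituted cyclohexenone gives the C3–C4 enolate regiospecifically and O-triflation fixes it, with no base contact at the epimerisable C2–H.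

Step 8
Reactants: 12 tert-butyldimethyl(prop-2-yn-1-yloxy)silane
Product: 13 tert-butyldimethyl{[2-(4,4,5,5-tetramethyl-1,3,2-dioxaborolan-2-yl)prop-2-en-1-yl]oxy}silane
Conditions: B2pin2, (SIMes)CuCl (5 mol%), NaOt-Bu (cat.), MeOH, THF, −50 °C → rt
Reagents that add atoms: bis(pinacolato)diboron, CC1(C)OB(OC1(C)C)B1OC(C)(C)C(C)(C)O1
Why: NHC–copper-catalysed protoboration of a terminal alkyne, in which an N-aryl NHC ligand and the propargylic ether direct boron to the internal carbon (α-vinylboronate) and methanol protonates the alkenylcopper.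

Step 9
Reactants: 11 (4S,5S,6S)-5-allyl-6-[3-(tert-butyldimethylsilyloxy)propyl]-4,5-dimethyl-4-(triethylsilyloxy)cyclohex-1-en-1-yl trifluoromethanesulfonate; 13 tert-butyldimethyl{[2-(4,4,5,5-tetramethyl-1,3,2-dioxaborolan-2-yl)prop-2-en-1-yl]oxy}silane
Product: 14 the 2,3-disubstituted 1,3-diene in which the triflate of 11 is replaced by a 3-(tert-butyldimethylsilyloxy)prop-1-en-2-yl group (ring stereocentres as in 11)
Conditions: Pd(dppf)Cl2 (5 mol%), aq. K3PO4, THF, 60 °C
Reagents that add atoms: none
Why: Suzuki–Miyaura coupling of an alkenyl triflate with a 1,1-disubstituted alkenylboronate, which should not be diverted by a Heck reaction with the C1 allyl group because that cyclisation would need a bridgehead alkene.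

Step 10
Reactants: 14 the 1,3-diene from step 9
Product: 15 the (Z)-tetrasubstituted alkene in which ring C3 carries an exocyclic =C(CH3)CH2OTBS group with CH2OTBS cis to C2 and CH3 cis to C4 (C1 allyl; C2 3-(TBSO)propyl; C6 OTES; stereocentres as in 11)
Conditions: (η6-naphthalene)Cr(CO)3 (20 mol%), H2 (70 atm), acetone, 25–45 °C
Reagents that add atoms: none
Why: Arene–Cr(CO)3-catalysed 1,4-hydrogenation of a 1,3-diene, in which H2 is added to the two termini (C4 and the exocyclic CH2) of the s-cis η4-bound diene, so the new C3=C bond must form with the new CH3 cis to C4 and CH2OTBS cis to C2 (Z), while isolated alkenes such as the allyl group are not reduced and no stereogenic carbon is created.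

Step 11
Reactants: 15 the (Z)-tetrasubstituted alkene from step 10
Product: 17 the primary alcohol in which the C1 allyl group of 15 has become a 3-hydroxypropyl group, via B-alkyl-9-BBN 16 (not isolated)
Conditions: 9-BBN, THF, 0 °C → rt; then NaOH, H2O2, 0 °C
Reagents that add atoms: hydrogen peroxide, OO
Why: Anti-Markovnikov hydroboration–oxidation, 9-BBN reacting only with the monosubstituted alkene and leaving the tetrasubstituted alkene untouched.

Step 12
Reactants: 17 the primary alcohol from step 11
Product: 18 the aldehyde in which C1 carries a 3-oxopropyl group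
Conditions: Dess–Martin periodinane, NaHCO3, CH2Cl2, 0 °C → rt
Reagents that add atoms: none
Why: Dess–Martin oxidation of a primary alcohol under buffered conditions stops at the aldehyde and spares silyl ethers and the alkene.

Step 13
Reactants: 18 the aldehyde from step 12
Product: 19 the (Z)-alkenyl iodide in which C1 carries a (Z)-4-iodopent-3-en-1-yl group (iodine cis to the chain)
Conditions: EtPPh3I, n-BuLi, THF, rt; I2, −78 °C; NaHMDS, −20 °C; then 18, −78 → −20 °C
Reagents that add atoms: ethyltriphenylphosphonium iodide, CC[P+](c1ccccc1)(c1ccccc1)c1ccccc1.[I-]; iodine, II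
Why: Wittig olefination with the α-iodoethylidene ylide (Stork–Zhao type, Zhao variant), which under kinetic control as for non-stabilised ylides should give the 2-iodoalk-2-ene with iodine cis to the chain.

Step 14
Reactants: 20 geranyl bromide
Product: 21 homogeranyl pinacolboronate, 2-[(3E)-4,8-dimethylnona-3,7-dien-1-yl]-4,4,5,5-tetramethyl-1,3,2-dioxaborolane
Conditions: CH2(Bpin)2, NaOt-Bu, THF, rt
Reagents that add atoms: bis[(pinacolato)boryl]methane, CC1(C)OB(CB2OC(C)(C)C(C)(C)O2)OC1(C)C
Why: Deborylative alkylation, in which alkoxide attack on one boron of the geminal bis(boronate) releases an α-boryl carbanion that displaces the primary allylic bromide at the unhindered CH2 (SN2, not SN2′ at the trisubstituted carbon), leaving the E alkene untouched.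

Step 15
Reactants: 19 the (Z)-alkenyl iodide from step 13; 21 homogeranyl pinacolboronate
Product: 25 tris-silylated iridal precursor with the complete (E,E)-homofarnesyl side chain on C1 (C2 3-(TBSO)propyl; C3 (Z)-=C(CH3)CH2OTBS; C6 OTES), via alkenyllithium 22 (not isolated), via boronate complex 23 (not isolated), via β-iodoboronic ester 24 (not isolated)
Conditions: 19, t-BuLi (2.1 equiv), Et2O/THF, −78 °C; 21, −78 → 0 °C; I2, THF/MeOH, −78 °C; NaOMe, MeOH, −78 °C → rt
Reagents that add atoms: none
Why: Iodine–lithium exchange of 19 proceeds with retention and the alkenyllithium adds to the boron of 21 to give a tetracoordinate boronate. Iodine then activates the boronate alkene as an iodonium ion and triggers a stereospecific 1,2-migration of the primary homogeranyl group from boron to the adjacent carbon, anti to the new C–I bond, which forms the CH2–C(CH3) bond; methoxide finally induces anti β-elimination of boron and iodine. The closest known reaction type is the Zweifel olefination of alkenyllithiums with pinacol boronic esters, including α-substituted alkenyl partners that give trisubstituted alkenes. No ring is closed and no stereogenic carbon survives. The only stereo-element, the alkene geometry, is controlled by the anti-migration/anti-elimination sequence, which places homogeranyl trans to the chain that was cis to boron, so the Z iodide gives the E alkene. The step needs iodine to select the electron-rich boronate alkene over the two isolated trisubstituted alkenes and the tetrasubstituted allylic ether, which the far higher nucleophilicity of the boronate at −78 °C with stoichiometric iodine should secure, and it needs the absence of acidic or electrophilic groups, which full silyl protection secures.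

Step 16
Reactants: 25 the tris-silylated coupling product
Product: 26 the triol (iridal with CH2OH in place of CHO)
Conditions: TBAF, THF, rt → 45 °C
Reagents that add atoms: none
Why: Fluoride-induced desilylation removes both TBS ethers and the tertiary TES ether under non-acidic conditions that the polyene and the allylic alcohol tolerate.

Step 17
Reactants: 26 the triol
Product: 27 iridal
Conditions: activated MnO2, CH2Cl2, rt
Reagents that add atoms: none
Why: Manganese dioxide oxidises only the allylic primary alcohol, so the enal should form with retention of the Z geometry while the saturated primary and the tertiary alcohol remain.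

**Compound list**

1 | 4,4-dimethoxycyclohexa-2,5-dien-1-one | COC1(OC)C=CC(=O)C=C1 | starting material
2 | tert-butyl(3-iodopropoxy)dimethylsilane | CC(C)(C)[Si](C)(C)OCCCI | starting material
3 | bis[3-(tert-butyldimethylsilyloxy)propyl]zinc | CC(C)(C)[Si](C)(C)OCCC[Zn]CCCO[Si](C)(C)C(C)(C)C | intermediate (not isolated)
4 | (S)-5-[3-(tert-butyldimethylsilyloxy)propyl]-4,4-dimethoxycyclohex-2-en-1-one | O=C1C[C@H](CCCO[Si](C)(C)C(C)(C)C)C(OC)(OC)C=C1 | intermediate
5 | (5S,6S)-5-[3-(tert-butyldimethylsilyloxy)propyl]-4,4-dimethoxy-6-methylcyclohex-2-en-1-one (methyl trans to the chain) | C[C@H]1[C@H](CCCO[Si](C)(C)C(C)(C)C)C(OC)(OC)C=CC1=O | intermediate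
6 | (5S,6S)-6-allyl-5-[3-(tert-butyldimethylsilyloxy)propyl]-4,4-dimethoxy-6-methylcyclohex-2-en-1-one (allyl trans to the chain) | C=CC[C@@]1(C)[C@H](CCCO[Si](C)(C)C(C)(C)C)C(OC)(OC)C=CC1=O | intermediate
7 | (1S,5S,6S)-6-allyl-5-[3-(tert-butyldimethylsilyloxy)propyl]-4,4-dimethoxy-1,6-dimethylcyclohex-2-en-1-ol (OH cis to the C6 methyl) | C=CC[C@@]1(C)[C@H](CCCO[Si](C)(C)C(C)(C)C)C(OC)(OC)C=C[C@]1(C)O | intermediate
8 | (4S,5S,6S)-5-allyl-6-[3-(tert-butyldimethylsilyloxy)propyl]-4-hydroxy-4,5-dimethylcyclohex-2-en-1-one | C=CC[C@@]1(C)[C@H](CCCO[Si](C)(C)C(C)(C)C)C(=O)C=C[C@]1(C)O | intermediate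
9 | (4S,5S,6S)-5-allyl-6-[3-(tert-butyldimethylsilyloxy)propyl]-4,5-dimethyl-4-(triethylsilyloxy)cyclohex-2-en-1-one | C=CC[C@@]1(C)[C@H](CCCO[Si](C)(C)C(C)(C)C)C(=O)C=C[C@]1(C)O[Si](CC)(CC)CC | intermediate
10 | lithium C3–C4 enolate from conjugate reduction of 9 | C=CC[C@@]1(C)[C@H](CCCO[Si](C)(C)C(C)(C)C)C(O[Li])=CC[C@]1(C)O[Si](CC)(CC)CC | intermediate (not isolated)
11 | (4S,5S,6S)-5-allyl-6-[3-(tert-butyldimethylsilyloxy)propyl]-4,5-dimethyl-4-(triethylsilyloxy)cyclohex-1-en-1-yl trifluoromethanesulfonate | C=CC[C@@]1(C)[C@H](CCCO[Si](C)(C)C(C)(C)C)C(OS(=O)(=O)C(F)(F)F)=CC[C@]1(C)O[Si](CC)(CC)CC | intermediate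
12 | tert-butyldimethyl(prop-2-yn-1-yloxy)silane | C#CCO[Si](C)(C)C(C)(C)C | starting material
13 | tert-butyldimethyl{[2-(pinacolboryl)prop-2-en-1-yl]oxy}silane | C=C(CO[Si](C)(C)C(C)(C)C)B1OC(C)(C)C(C)(C)O1 | intermediate
14 | 1,3-diene: 11 with OTf replaced by 3-(tert-butyldimethylsilyloxy)prop-1-en-2-yl | C=CC[C@@]1(C)[C@H](CCCO[Si](C)(C)C(C)(C)C)C(C(=C)CO[Si](C)(C)C(C)(C)C)=CC[C@]1(C)O[Si](CC)(CC)CC | intermediate
15 | (Z)-tetrasubstituted alkene: C3 =C(CH3)CH2OTBS with CH2OTBS cis to C2; C1 allyl (α), CH3 (β); C2 3-(TBSO)propyl (β); C6 OTES (β), CH3 (α) | C=CC[C@@]1(C)[C@H](CCCO[Si](C)(C)C(C)(C)C)/C(=C(/C)CO[Si](C)(C)C(C)(C)C)CC[C@]1(C)O[Si](CC)(CC)CC | intermediate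
16 | B-alkyl-9-BBN adduct of the allyl group of 15 | C1CC2CCCC(C1)B2CCC[C@@]3(C)[C@H](CCCO[Si](C)(C)C(C)(C)C)/C(=C(/C)CO[Si](C)(C)C(C)(C)C)CC[C@]3(C)O[Si](CC)(CC)CC | intermediate (not isolated)
17 | primary alcohol: 15 with C1 3-hydroxypropyl in place of allyl | OCCC[C@@]1(C)[C@H](CCCO[Si](C)(C)C(C)(C)C)/C(=C(/C)CO[Si](C)(C)C(C)(C)C)CC[C@]1(C)O[Si](CC)(CC)CC | intermediate
18 | aldehyde: C1 3-oxopropyl | O=CCC[C@@]1(C)[C@H](CCCO[Si](C)(C)C(C)(C)C)/C(=C(/C)CO[Si](C)(C)C(C)(C)C)CC[C@]1(C)O[Si](CC)(CC)CC | intermediate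
19 | (Z)-alkenyl iodide: C1 (Z)-4-iodopent-3-en-1-yl | C/C(I)=C/CC[C@@]1(C)[C@H](CCCO[Si](C)(C)C(C)(C)C)/C(=C(/C)CO[Si](C)(C)C(C)(C)C)CC[C@]1(C)O[Si](CC)(CC)CC | intermediate
20 | geranyl bromide, (2E)-1-bromo-3,7-dimethylocta-2,6-diene | CC(C)=CCC/C(C)=C/CBr | starting material
21 | homogeranyl pinacolboronate | CC(C)=CCC/C(C)=C/CCB1OC(C)(C)C(C)(C)O1 | intermediate
22 | (Z)-alkenyllithium from 19 (lithium cis to the chain) | C/C([Li])=C/CC[C@@]1(C)[C@H](CCCO[Si](C)(C)C(C)(C)C)/C(=C(/C)CO[Si](C)(C)C(C)(C)C)CC[C@]1(C)O[Si](CC)(CC)CC | intermediate (not isolated)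
23 | lithium alkenyl(homogeranyl)pinacolboronate complex | C/C(=C/CC[C@@]1(C)[C@H](CCCO[Si](C)(C)C(C)(C)C)/C(=C(/C)CO[Si](C)(C)C(C)(C)C)CC[C@]1(C)O[Si](CC)(CC)CC)[B-]2(CC/C=C(\C)CCC=C(C)C)OC(C)(C)C(C)(C)O2.[Li+] | intermediate (not isolated)
24 | β-iodo tertiary boronic ester, anti adduct (one of the two diastereomers drawn; both give 25) | C[C@](B1OC(C)(C)C(C)(C)O1)(CC/C=C(\C)CCC=C(C)C)[C@H](I)CC[C@@]2(C)[C@H](CCCO[Si](C)(C)C(C)(C)C)/C(=C(/C)CO[Si](C)(C)C(C)(C)C)CC[C@]2(C)O[Si](CC)(CC)CC | intermediate (not isolated)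
25 | tris-silylated coupling product with the (E,E)-homofarnesyl chain | CC(C)=CCC/C(C)=C/CC/C(C)=C/CC[C@@]1(C)[C@H](CCCO[Si](C)(C)C(C)(C)C)/C(=C(/C)CO[Si](C)(C)C(C)(C)C)CC[C@]1(C)O[Si](CC)(CC)CC | intermediate
26 | triol (iridal with CH2OH in place of CHO) | CC(C)=CCC/C(C)=C/CC/C(C)=C/CC[C@@]1(C)[C@H](CCCO)/C(=C(/C)CO)CC[C@]1(C)O | intermediate
27 | iridal | CC(C)=CCC/C(C)=C/CC/C(C)=C/CC[C@@]1(C)[C@H](CCCO)/C(=C(/C)C=O)CC[C@]1(C)O | target

**Step count.** 17 steps in total. The longest linear sequence is 15 steps (steps 1–7, 9–13, 15–17).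

**Steps most likely to fail**

Step 15 (Zweifel coupling). The alkenyllithium may lose its geometry, or iodination of the polyene may outrun the 1,2-migration. The fallback is a stereoretentive B-alkyl Suzuki–Miyaura coupling that sets out from aldehyde 18 and returns at 25. Ohira–Bestmann homologation would give the terminal alkyne F1, and n-BuLi/MeI would give the methylalkyne F2. Hydrozirconation with excess Cp2Zr(H)Cl at 50 °C (zirconium equilibrates to the methyl-bearing carbon) followed by I2 would give the (E)-alkenyl iodide F3, with iodine trans to the chain. Separately, Wittig methylenation of commercial geranial would give (E)-4,8-dimethylnona-1,3,7-triene F4, and 9-BBN would hydroborate its terminal vinyl group to B-homogeranyl-9-BBN F5. Coupling of F3 with F5 [Pd(dppf)Cl2, AsPh3, Cs2CO3, DMF/THF/H2O] would give 25.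

Step 10 (1,4-hydrogenation). The hindered 2,3-disubstituted diene may not bind chromium in the s-cis form, or double bonds may migrate. The fallback sets out from triflate 11 and returns at 15. Stille coupling with tributyl(1-ethoxyvinyl)stannane (Pd(PPh3)4, LiCl) would give the enol ether F6, and mild aqueous acid would give the methyl ketone F7. Li/NH3 reduction of this s-trans enone and trapping of the enolate with PhNTf2 would give the tetrasubstituted enol triflate F8 with oxygen cis to C2, because A(1,3) strain keeps the methyl on the C4 side. Palladium-catalysed methoxycarbonylation (CO, MeOH, Et3N) would give the ester F9, DIBAL-H would give the allylic alcohol F10, and TBSCl/imidazole would give 15.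

Step 7 (reductive triflation). The bulky hydride may reduce the carbonyl (1,2) instead of adding to the neopentylic β-carbon. The fallback sets out from enone 6 and returns at 11, making the triflate by kinetic deprotonation of a saturated ketone instead. Conjugate reduction of 6 with Stryker's reagent would give the saturated ketone F11. MeMgBr/CeCl3 should add axially, anti to the axial C1 methyl, to give the tertiary alcohol F12. Ketal hydrolysis (PPTS, wet acetone) would give the hydroxy ketone F13, and TESOTf/2,6-lutidine would give the silyl ether F14. Kinetic deprotonation at the unhindered C4 (KHMDS, −78 °C) with PhNTf2 would give 11.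

**Further compounds**

F1 | step 15 | terminal alkyne: C1 but-3-yn-1-yl | C#CCC[C@@]1(C)[C@H](CCCO[Si](C)(C)C(C)(C)C)/C(=C(/C)CO[Si](C)(C)C(C)(C)C)CC[C@]1(C)O[Si](CC)(CC)CC
F2 | step 15 | methylalkyne: C1 pent-3-yn-1-yl | CC#CCC[C@@]1(C)[C@H](CCCO[Si](C)(C)C(C)(C)C)/C(=C(/C)CO[Si](C)(C)C(C)(C)C)CC[C@]1(C)O[Si](CC)(CC)CC
F3 | step 15 | (E)-alkenyl iodide: C1 (E)-4-iodopent-3-en-1-yl | C/C(I)=C\CC[C@@]1(C)[C@H](CCCO[Si](C)(C)C(C)(C)C)/C(=C(/C)CO[Si](C)(C)C(C)(C)C)CC[C@]1(C)O[Si](CC)(CC)CC
F4 | step 15 | (E)-4,8-dimethylnona-1,3,7-triene | C=C/C=C(\C)CCC=C(C)C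
F5 | step 15 | B-homogeranyl-9-BBN | CC(C)=CCC/C(C)=C/CCB1C2CCCC1CCC2
F6 | step 10 | enol ether: 11 with OTf replaced by 1-ethoxyvinyl | C=CC[C@@]1(C)[C@H](CCCO[Si](C)(C)C(C)(C)C)C(C(=C)OCC)=CC[C@]1(C)O[Si](CC)(CC)CC
F7 | step 10 | methyl ketone: 11 with OTf replaced by acetyl | C=CC[C@@]1(C)[C@H](CCCO[Si](C)(C)C(C)(C)C)C(C(C)=O)=CC[C@]1(C)O[Si](CC)(CC)CC
F8 | step 10 | tetrasubstituted enol triflate: C3 =C(CH3)OTf with OTf cis to C2 | C=CC[C@@]1(C)[C@H](CCCO[Si](C)(C)C(C)(C)C)/C(=C(/C)OS(=O)(=O)C(F)(F)F)CC[C@]1(C)O[Si](CC)(CC)CC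
F9 | step 10 | (Z)-methyl ester: C3 =C(CH3)CO2CH3 with ester cis to C2 | C=CC[C@@]1(C)[C@H](CCCO[Si](C)(C)C(C)(C)C)/C(=C(/C)C(=O)OC)CC[C@]1(C)O[Si](CC)(CC)CC
F10 | step 10 | (Z)-allylic alcohol: C3 =C(CH3)CH2OH | C=CC[C@@]1(C)[C@H](CCCO[Si](C)(C)C(C)(C)C)/C(=C(/C)CO)CC[C@]1(C)O[Si](CC)(CC)CC
F11 | step 7 | saturated ketone: 6 with C4–C5 reduced | C=CC[C@@]1(C)[C@H](CCCO[Si](C)(C)C(C)(C)C)C(OC)(OC)CCC1=O
F12 | step 7 | tertiary alcohol from methyl addition to F11 | C=CC[C@@]1(C)[C@H](CCCO[Si](C)(C)C(C)(C)C)C(OC)(OC)CC[C@]1(C)O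
F13 | step 7 | hydroxy ketone from ketal hydrolysis of F12 | C=CC[C@@]1(C)[C@H](CCCO[Si](C)(C)C(C)(C)C)C(=O)CC[C@]1(C)O
F14 | step 7 | triethylsilyl ether of F13 | C=CC[C@@]1(C)[C@H](CCCO[Si](C)(C)C(C)(C)C)C(=O)CC[C@]1(C)O[Si](CC)(CC)CC
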